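In a closed, stirred vessel at constant temperature, starting material and partner give product, and the runs vary the charge of each.

| flask | starting material | partner | time |
|---|---|---|---|
| teal | 0.500 M | 1.50 M |  |
| red | 0.300 M | 1.30 M |  |
| grey | 0.500 M | 0.750 M |  |
| amber | 0.750 M | 1.50 M |  |
| green | 0.500 M | 0.230 M | 9.5 min |

| run | time / min | [product] / M |
|---|---|---|
| teal run | 1.9 | 0.059 |
| teal run | 3.8 | 0.130 |
| teal run | 5.7 | 0.203 |
| teal run | 7.6 | 0.269 |
| teal run | 9.5 | 0.336 |
| red run | 1.9 | 0.037 |
| red run | 3.8 | 0.080 |
| red run | 5.7 | 0.114 |
| red run | 7.6 | 0.148 |
| red run | 9.5 | 0.187 |
| grey run | 1.9 | 0.023 |
| grey run | 3.8 | 0.054 |
| grey run | 5.7 | 0.079 |
| grey run | 7.6 | 0.123 |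
| grey run | 9.5 | 0.153 |
| amber run | 1.9 | 0.082 |
| amber run | 3.8 | 0.172 |
| amber run | 5.7 | 0.288 |
| amber run | 7.6 | 0.396 |
| amber run | 9.5 | 0.504 |

(standard deviation of a reading: 0.003 M)

- Overall: starting material + partner -> product.
- Constant volume, constant temperature.
- What is held in complexes is read along with the free species.
- "The second partner" is partner.
- An order is taken over about fifteen percent of the charge, up and down.

* apparent order in [starting material] of the starting rate, round the charge of the teal run (the rate where two percent of its starting material have turned into product) (one fixed amount of product, the same in the runs compared)
* apparent order in [partner] of the starting rate, round the charge of the teal run (the rate where two percent of its starting material have turned into product)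
* the red run starts with 0.200 M less of starting material and of partner than the teal run, and with no product. Compared where both hold the same amount of starting material, once fifteen percent of what the red run was charged with has turned into product, is the red run faster, slower or alike (within a tenth)?
* product in the green run at 9.5 min, as a share of the starting material charged

Amber's last step of product is larger than its first, so the amber curve steepens as product builds, and at 1.9 min amber holds more product than teal. I therefore compare the two runs at one amount of product. Teal needs 3.8 min to make product equal to 26.0% of its charge of starting material. Amber, with 1.50 times that charge and the same partner, makes this amount by 2.91 min, read between its first two readings. That gives 0.655, the equal-product order: the logarithm of the ratio of the times to one amount of product, divided by the logarithm of the ratio of the charges. It is a reading, and I commit to it for the order in starting material.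

The forecast gives 0.8 and 1.15 for the orders, slower for the red run and 6% for the green run. It takes its order in starting material from “Amber against teal”, the same pair of runs as mine, and its value is higher than my reading.

The simulation gives orders of 0.59 and 1.1. The red run is slower, at 0.51 of the teal rate, and the green run reaches 5.84%.

    2 partner ⇌ reagent dimer, settled at all times (3.210 M⁻¹)
    starting material + reagent dimer → product + partner (0.4014 M⁻¹ min⁻¹)
    starting material + partner + product → 2 product (2.874 M⁻² min⁻¹)
    2 starting material ⇌ idle substrate dimer, settled at all times (10.70 M⁻¹)

The flask parts from the forecast on the order in starting material. With the idle substrate dimer taken away, that order is 1.0 instead of 0.59, so the pairing of starting material, a resting state off the path to product, holds it down. The red run holds 60.0% of teal's starting material and 86.7% of its partner. With the equal-product order and the partner order of 1.1, I put the red start at 0.608 of teal's, and the simulated rates give 0.624.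

The data were computed from invented constants; scatter was added.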